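The five-membered lactone is disconnected at C7a–C1, C3a–C3 and O2–C1 (phthalide numbering), which leaves an aryne with its triple bond between C3a and C7a. The structural feature exploited is the ortho placement of the lactone carbonyl carbon (on C7a) and methylene carbon (on C3a) next to the C4 oxygen: as a methoxymethyl ether this oxygen polarises the aryne, so that tert-butyl isocyanide enters at C7a, the C3a anion captures formaldehyde and the resulting alkoxide closes the iminolactone, all in one operation. The precursor is a 2-silylaryl triflate (silicon on C7a, triflate on C3a) already bearing the C6 methoxy group, the complete C5 side-chain ether with its tertiary alcohol silylated, and the C4 acetal.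

Key step: step 11

Remarks on the chemistry:
- Ring positions in the Why lines use phthalide numbering (C1, O2, C3, C3a, C4–C7, C7a), also for the arene precursors; side-chain carbons are counted from the OCH2 carbon.
- Formaldehyde is assumed to be used as the monomer, as a THF solution made just before use by cracking commercial paraformaldehyde.
- The C=N geometry of the imidate is left open because the nitrogen is removed in the following step.
- The temporary C5 protecting group is benzyl, removed by neutral hydrogenolysis before the alkenes are introduced.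
- THF with KF/18-crown-6 is chosen for the annulation so that no acidic solvent proton competes for the aryl anion.

Step 1
Reactants: 1 (2E,6E)-farnesol
Product: 2 (2E,6E)-10-bromo-3,7,11-trimethyldodeca-2,6-diene-1,11-diol (racemic at C10)
Conditions: NBS (1.1 equiv), THF/H2O (2:1), 0 °C
Reagents that add atoms: N-bromosuccinimide, O=C1CCC(=O)N1Br; water, O
Why: Bromohydrin formation (van Tamelen conditions): in aqueous THF the polyene coils so that only the terminal trisubstituted alkene is brominated and water opens the bromonium ion at the tertiary carbon; the C10 stereocenter forms as a racemate and is erased in step 2.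

Step 2
Reactants: 2 (2E,6E)-10-bromo-3,7,11-trimethyldodeca-2,6-diene-1,11-diol
Product: 3 (2E,6E)-3,7,11-trimethyldodeca-2,6-diene-1,11-diol
Conditions: Bu3SnH (1.3 equiv), AIBN (cat.), PhMe, 80 °C
Reagents that add atoms: none
Why: Radical chain dehalogenation of a secondary alkyl bromide with tin hydride, which leaves hydroxyl groups and trisubstituted alkenes alone because the C10 radical has only disfavoured 4-exo and 5-endo cyclisations open to it.

Step 3
Reactants: 4 2,3-dihydroxy-4-methoxybenzaldehyde
Product: 5 3-(benzyloxy)-2-hydroxy-4-methoxybenzaldehyde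
Conditions: NaH (2.2 equiv), DMSO, rt; BnBr (1.0 equiv), rt; aq. HCl work-up
Reagents that add atoms: benzyl bromide, BrCc1ccccc1
Why: Williamson etherification of the dianion: the 2-phenoxide is conjugated with and chelated to the formyl group, so one equivalent of benzyl bromide should alkylate only the more nucleophilic 3-phenoxide.

Step 4
Reactants: 5 3-(benzyloxy)-2-hydroxy-4-methoxybenzaldehyde
Product: 6 3-(benzyloxy)-4-methoxy-2-(methoxymethoxy)benzaldehyde
Conditions: MOMCl (1.5 equiv), i-Pr2NEt (2 equiv), CH2Cl2, 0 °C → rt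
Reagents that add atoms: chloromethyl methyl ether, COCCl
Why: Acetal protection of a phenol by O-alkylation with a chloromethyl ether, an electrophile reactive enough to capture even the hydrogen-bonded ortho-hydroxy aldehyde.

Step 5
Reactants: 6 3-(benzyloxy)-4-methoxy-2-(methoxymethoxy)benzaldehyde
Product: 8 3-(benzyloxy)-4-methoxy-2-(methoxymethoxy)phenol, via aryl formate 7 (not isolated)
Conditions: mCPBA (1.3 equiv), CH2Cl2, 0 °C → rt; then K2CO3 (0.2 equiv), MeOH, rt
Reagents that add atoms: meta-chloroperoxybenzoic acid, O=C(OO)c1cccc(Cl)c1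
Why: Baeyer–Villiger (Dakin-type) oxidation: the aryl group, made electron-rich by its ortho and para oxygens, migrates in the Criegee intermediate to give formate 7, which base-catalysed methanolysis cleaves to the phenol.

Step 6
Reactants: 8 3-(benzyloxy)-4-methoxy-2-(methoxymethoxy)phenol
Product: 9 3-(benzyloxy)-6-bromo-4-methoxy-2-(methoxymethoxy)phenol
Conditions: NBS (1.0 equiv), i-Pr2NH (10 mol%), CH2Cl2, −78 → 0 °C
Reagents that add atoms: N-bromosuccinimide, O=C1CCC(=O)N1Br
Why: Amine-mediated ortho-bromination of a phenol (electrophilic aromatic substitution): the free hydroxyl is the strongest donor, its para position is blocked by the methoxy group, and the N-bromoamine is delivered by hydrogen bonding to the single open ortho carbon.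

Step 7
Reactants: 9 3-(benzyloxy)-6-bromo-4-methoxy-2-(methoxymethoxy)phenol
Product: 13 3-(benzyloxy)-4-methoxy-2-(methoxymethoxy)-6-(trimethylsilyl)phenyl trifluoromethanesulfonate, via silyl ether 10 (not isolated), via aryllithium 11 (not isolated), via lithium phenoxide 12 (not isolated)
Conditions: HMDS, THF, 65 °C, then evaporate; n-BuLi (1.1 equiv), THF, −100 → −78 °C; Tf2O (1.2 equiv), −100 °C → rt
Reagents that add atoms: hexamethyldisilazane, C[Si](C)(C)N[Si](C)(C)C; trifluoromethanesulfonic anhydride, O=S(=O)(OS(=O)(=O)C(F)(F)F)C(F)(F)F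
Why: O-silylation, bromine–lithium exchange and 1,3 O-to-C silyl shift (retro-Brook rearrangement) give the ortho-silyl phenoxide 12, which is triflated in the same flask; this is the standard entry to 2-silylaryl triflates and the exchange at −100 °C outruns any attack on the benzyl or acetal groups.

Step 8
Reactants: 13 3-(benzyloxy)-4-methoxy-2-(methoxymethoxy)-6-(trimethylsilyl)phenyl trifluoromethanesulfonate
Product: 14 3-hydroxy-4-methoxy-2-(methoxymethoxy)-6-(trimethylsilyl)phenyl trifluoromethanesulfonate
Conditions: H2 (1 atm), 10% Pd/C, EtOAc, rt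
Reagents that add atoms: none
Why: Hydrogenolysis of an aryl benzyl ether over palladium on carbon under neutral conditions, which should leave the aryl triflate (reduced only when a base is present), the aryl–silicon bond and the acetal intact.

Step 9
Reactants: 14 3-hydroxy-4-methoxy-2-(methoxymethoxy)-6-(trimethylsilyl)phenyl trifluoromethanesulfonate; 3 (2E,6E)-3,7,11-trimethyldodeca-2,6-diene-1,11-diol
Product: 15 3-{[(2E,6E)-11-hydroxy-3,7,11-trimethyldodeca-2,6-dien-1-yl]oxy}-4-methoxy-2-(methoxymethoxy)-6-(trimethylsilyl)phenyl trifluoromethanesulfonate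
Conditions: PPh3 (1.3 equiv), DIAD (1.3 equiv), THF, 0 °C → rt
Reagents that add atoms: none
Why: Mitsunobu etherification: only the primary allylic hydroxyl of 3 is activated as the oxyphosphonium ion, the tertiary hydroxyl being too hindered, and the phenoxide displaces it by SN2 at the primary carbon so that both E double bonds stay in place.

Step 10
Reactants: 15 3-{[(2E,6E)-11-hydroxy-3,7,11-trimethyldodeca-2,6-dien-1-yl]oxy}-4-methoxy-2-(methoxymethoxy)-6-(trimethylsilyl)phenyl trifluoromethanesulfonate
Product: 16 4-methoxy-2-(methoxymethoxy)-3-{[(2E,6E)-3,7,11-trimethyl-11-(triethylsilyloxy)dodeca-2,6-dien-1-yl]oxy}-6-(trimethylsilyl)phenyl trifluoromethanesulfonate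
Conditions: TESCl (2 equiv), imidazole (4 equiv), DMAP (0.1 equiv), DMF, rt → 40 °C
Reagents that add atoms: chlorotriethylsilane, CC[Si](Cl)(CC)CC
Why: Silylation of the dimethylcarbinol with the small triethylsilyl chloride under imidazole/DMAP catalysis, chosen instead of a silyl triflate so that the aryl methoxymethyl ether, the aryl triflate and the aryl silane are not touched.

Step 11
Reactants: 16 4-methoxy-2-(methoxymethoxy)-3-{[(2E,6E)-3,7,11-trimethyl-11-(triethylsilyloxy)dodeca-2,6-dien-1-yl]oxy}-6-(trimethylsilyl)phenyl trifluoromethanesulfonate; 17 tert-butyl isocyanide; 18 formaldehyde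
Product: 22 N-tert-butyl-6-methoxy-4-(methoxymethoxy)-5-{[(2E,6E)-3,7,11-trimethyl-11-(triethylsilyloxy)dodeca-2,6-dien-1-yl]oxy}isobenzofuran-1(3H)-imine (C=N geometry open), via aryne 19 (not isolated), via nitrilium aryl anion 20 (not isolated), via nitrilium alkoxide 21 (not isolated)
Conditions: KF (3 equiv), 18-crown-6 (3 equiv), 17 (2 equiv), 18 (4 equiv, monomer in THF), THF, −20 → 0 °C
Reagents that add atoms: none
Why: Fluoride removes the trimethylsilyl group of 16 and triflate leaves from the neighbouring carbon, giving aryne 19 with its triple bond between C3a and C7a. The C4 methoxymethoxy group, a σ-acceptor directly beside C3a, distorts the aryne so that the isocyanide carbon of 17 attacks the remote, unhindered C7a and the negative charge develops at C3a next to that oxygen (20); the weak, opposed remote effects of the C5 and C6 oxygens roughly cancel and C7 carries only hydrogen. Carbanion 20 adds to formaldehyde 18 to give alkoxide 21, which closes onto the nitrilium carbon by 5-exo-dig attack, so the C7a–C1, C3a–C3 and O2–C1 bonds and the five-membered ring form in one operation. The closest known reaction type is the fluoride-triggered three-component coupling of arynes, isocyanides and aldehydes to 1-iminoisobenzofurans. No stereocenter is created, and the regiochemistry needed (carbonyl carbon on C7a, methylene on C3a) rests on the C4 acetal alone. The hindered tertiary triethylsilyl ether should resist fluoride far longer than the triflate-activated aryl silane and keeps the hydroxyl from protonating 20, which is also why THF is used.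

Step 12
Reactants: 22 N-tert-butyl-6-methoxy-4-(methoxymethoxy)-5-{[(2E,6E)-3,7,11-trimethyl-11-(triethylsilyloxy)dodeca-2,6-dien-1-yl]oxy}isobenzofuran-1(3H)-imine
Product: 23 5-{[(2E,6E)-11-hydroxy-3,7,11-trimethyldodeca-2,6-dien-1-yl]oxy}-6-methoxy-4-(methoxymethoxy)isobenzofuran-1(3H)-one
Conditions: AcOH/THF/H2O (3:1:1), rt → 40 °C
Reagents that add atoms: water, O
Why: Acid-catalysed hydrolysis of a cyclic imidate, in which the protonated tetrahedral intermediate expels tert-butylamine and leaves the lactone, runs alongside acidic solvolysis of the triethylsilyl ether, while aqueous acetic acid is too weak to cleave the aryl acetal or ionise the allylic aryl ether.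

Step 13
Reactants: 23 5-{[(2E,6E)-11-hydroxy-3,7,11-trimethyldodeca-2,6-dien-1-yl]oxy}-6-methoxy-4-(methoxymethoxy)isobenzofuran-1(3H)-one
Product: 25 farnesylemefuranone E (4-hydroxy-5-{[(2E,6E)-11-hydroxy-3,7,11-trimethyldodeca-2,6-dien-1-yl]oxy}-6-methoxyisobenzofuran-1(3H)-one), via bis-silyl ether 24 (not isolated)
Conditions: TMSOTf (4 equiv), 2,2'-bipyridyl (6 equiv), MeCN, 0 °C → rt; then H2O, rt
Reagents that add atoms: none
Why: Chemoselective cleavage of an aromatic methoxymethyl ether by the TMSOTf/2,2'-bipyridyl pair, which exchanges the acetal for an aryl trimethylsilyl ether under buffered aprotic conditions that should spare the allylic aryl ether and the lactone; the tertiary alcohol is silylated in passing and both trimethylsilyl ethers of 24 hydrolyse in the aqueous stage.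

Compound list
1 | (2E,6E)-farnesol | CC(C)=CCC/C(C)=C/CC/C(C)=C/CO | starting material
2 | (2E,6E)-10-bromo-3,7,11-trimethyldodeca-2,6-diene-1,11-diol (racemic at C10) | CC(C)(O)C(Br)CC/C(C)=C/CC/C(C)=C/CO | intermediate
3 | (2E,6E)-3,7,11-trimethyldodeca-2,6-diene-1,11-diol | CC(C)(O)CCC/C(C)=C/CC/C(C)=C/CO | intermediate
4 | 2,3-dihydroxy-4-methoxybenzaldehyde | COc1ccc(C=O)c(O)c1O | starting material
5 | 3-(benzyloxy)-2-hydroxy-4-methoxybenzaldehyde | COc1ccc(C=O)c(O)c1OCc1ccccc1 | intermediate
6 | 3-(benzyloxy)-4-methoxy-2-(methoxymethoxy)benzaldehyde | COCOc1c(C=O)ccc(OC)c1OCc1ccccc1 | intermediate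
7 | 3-(benzyloxy)-4-methoxy-2-(methoxymethoxy)phenyl formate | COCOc1c(OC=O)ccc(OC)c1OCc1ccccc1 | intermediate
8 | 3-(benzyloxy)-4-methoxy-2-(methoxymethoxy)phenol | COCOc1c(O)ccc(OC)c1OCc1ccccc1 | intermediate
9 | 3-(benzyloxy)-6-bromo-4-methoxy-2-(methoxymethoxy)phenol | COCOc1c(O)c(Br)cc(OC)c1OCc1ccccc1 | intermediate
10 | [3-(benzyloxy)-6-bromo-4-methoxy-2-(methoxymethoxy)phenoxy]trimethylsilane | COCOc1c(O[Si](C)(C)C)c(Br)cc(OC)c1OCc1ccccc1 | intermediate
11 | [3-(benzyloxy)-4-methoxy-2-(methoxymethoxy)-6-lithiophenoxy]trimethylsilane | COCOc1c(O[Si](C)(C)C)c([Li])cc(OC)c1OCc1ccccc1 | intermediate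
12 | lithium 3-(benzyloxy)-4-methoxy-2-(methoxymethoxy)-6-(trimethylsilyl)phenoxide | COCOc1c([O-])c([Si](C)(C)C)cc(OC)c1OCc1ccccc1.[Li+] | intermediate
13 | 3-(benzyloxy)-4-methoxy-2-(methoxymethoxy)-6-(trimethylsilyl)phenyl trifluoromethanesulfonate | COCOc1c(OS(=O)(=O)C(F)(F)F)c([Si](C)(C)C)cc(OC)c1OCc1ccccc1 | intermediate
14 | 3-hydroxy-4-methoxy-2-(methoxymethoxy)-6-(trimethylsilyl)phenyl trifluoromethanesulfonate | COCOc1c(OS(=O)(=O)C(F)(F)F)c([Si](C)(C)C)cc(OC)c1O | intermediate
15 | 3-{[(2E,6E)-11-hydroxy-3,7,11-trimethyldodeca-2,6-dien-1-yl]oxy}-4-methoxy-2-(methoxymethoxy)-6-(trimethylsilyl)phenyl trifluoromethanesulfonate | COc1cc([Si](C)(C)C)c(OS(=O)(=O)C(F)(F)F)c(OCOC)c1OC/C=C(\C)CC/C=C(\C)CCCC(C)(C)O | intermediate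
16 | 4-methoxy-2-(methoxymethoxy)-3-{[(2E,6E)-3,7,11-trimethyl-11-(triethylsilyloxy)dodeca-2,6-dien-1-yl]oxy}-6-(trimethylsilyl)phenyl trifluoromethanesulfonate (aryne precursor) | COc1cc([Si](C)(C)C)c(OS(=O)(=O)C(F)(F)F)c(OCOC)c1OC/C=C(\C)CC/C=C(\C)CCCC(C)(C)O[Si](CC)(CC)CC | intermediate
17 | tert-butyl isocyanide | CC(C)(C)[N+]#[C-] | starting material
18 | formaldehyde (monomer, from paraformaldehyde) | C=O | starting material
19 | 5-methoxy-3-(methoxymethoxy)-4-{[(2E,6E)-3,7,11-trimethyl-11-(triethylsilyloxy)dodeca-2,6-dien-1-yl]oxy}-1,2-didehydrobenzene (aryne) | COC1=CC#CC(OCOC)=C1OC/C=C(\C)CC/C=C(\C)CCCC(C)(C)O[Si](CC)(CC)CC | intermediate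
20 | N-tert-butyl nitrilium on C7a with aryl anion on C3a (zwitterion) | COc1cc(C#[N+]C(C)(C)C)[c-]c(OCOC)c1OC/C=C(\C)CC/C=C(\C)CCCC(C)(C)O[Si](CC)(CC)CC | intermediate
21 | N-tert-butyl nitrilium on C7a with oxidomethyl group on C3a (zwitterion) | COc1cc(C#[N+]C(C)(C)C)c(C[O-])c(OCOC)c1OC/C=C(\C)CC/C=C(\C)CCCC(C)(C)O[Si](CC)(CC)CC | intermediate
22 | N-tert-butyl-6-methoxy-4-(methoxymethoxy)-5-{[(2E,6E)-3,7,11-trimethyl-11-(triethylsilyloxy)dodeca-2,6-dien-1-yl]oxy}isobenzofuran-1(3H)-imine | COc1cc2c(c(OCOC)c1OC/C=C(\C)CC/C=C(\C)CCCC(C)(C)O[Si](CC)(CC)CC)COC2=NC(C)(C)C | intermediate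
23 | 5-{[(2E,6E)-11-hydroxy-3,7,11-trimethyldodeca-2,6-dien-1-yl]oxy}-6-methoxy-4-(methoxymethoxy)isobenzofuran-1(3H)-one | COc1cc2c(c(OCOC)c1OC/C=C(\C)CC/C=C(\C)CCCC(C)(C)O)COC2=O | intermediate
24 | 6-methoxy-4-(trimethylsilyloxy)-5-{[(2E,6E)-3,7,11-trimethyl-11-(trimethylsilyloxy)dodeca-2,6-dien-1-yl]oxy}isobenzofuran-1(3H)-one | COc1cc2c(c(O[Si](C)(C)C)c1OC/C=C(\C)CC/C=C(\C)CCCC(C)(C)O[Si](C)(C)C)COC2=O | intermediate
25 | farnesylemefuranone E | COc1cc2c(c(O)c1OC/C=C(\C)CC/C=C(\C)CCCC(C)(C)O)COC2=O | target

Total step count: 13 (2 for the side chain, 11 on the aromatic line).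
Longest linear sequence: 11 steps (4 to 25, steps 3–13).

The three steps most likely to fail

1. Step 11 (key step). The C3a carbanion may be protonated before it meets formaldehyde, which would give only the simple N-tert-butyl benzamide after work-up. Formaldehyde may also oligomerise under fluoride and starve the anion. The fallback sets out from aldehyde 6, whose formyl carbon already sits on the future C3a, and builds the lactone by directed metalation. Aldehyde 6 is converted in situ into its α-amino alkoxide with LiN(Me)CH2CH2NMe2 (THF, −20 °C) and lithiated with n-BuLi at the only free position beside the masked formyl group, the future C7a (Comins-type ortho-lithiation). A CO2 quench and mild acidification should give 4-(benzyloxy)-2-formyl-5-methoxy-3-(methoxymethoxy)benzoic acid F1. NaBH4 in MeOH followed by acidification to pH 3 reduces the formyl group and lactonises to 5-(benzyloxy)-6-methoxy-4-(methoxymethoxy)isobenzofuran-1(3H)-one F2. Hydrogenolysis (H2, Pd/C, EtOAc) frees 5-hydroxy-6-methoxy-4-(methoxymethoxy)isobenzofuran-1(3H)-one F3. Mitsunobu coupling of F3 with diol 3 (PPh3, DIAD, THF) comes back to the route at 23, before step 13.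

2. Step 6. Bromine may enter ortho to the methoxy group instead of ortho to the hydroxyl, or the para-methoxyphenol may be oxidised towards a quinone. The fallback sets out from phenol 8, replaces steps 6 and 7, and installs silicon by carbamate-directed ortho-metalation without any halogenation. Phenol 8 and isopropyl isocyanate (Et3N cat., CH2Cl2) should give 3-(benzyloxy)-4-methoxy-2-(methoxymethoxy)phenyl isopropylcarbamate F4. Transient N-silylation (TMSOTf, TMEDA, Et2O), lithiation at the only free ortho position with n-BuLi/TMEDA at −78 °C, TMSCl quench and aqueous work-up give 3-(benzyloxy)-4-methoxy-2-(methoxymethoxy)-6-(trimethylsilyl)phenyl isopropylcarbamate F5. Et2NH and DBU in MeCN at 40 °C then release the phenoxide, which PhNTf2 triflates in the same flask. The fallback comes back to the route at 13.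

3. Step 13. The doubly flanked acetal may leave slowly, so that ionisation of the allylic aryl ether or loss of the tertiary hydroxyl competes and the side chain is damaged before the phenol is freed. The fallback takes the acetal off before the side chain is attached. It sets out from 13, which is itself a 2-silylaryl triflate. Under the conditions of step 11 with 17 and 18, 13 should give N-tert-butyl-5-(benzyloxy)-6-methoxy-4-(methoxymethoxy)isobenzofuran-1(3H)-imine F6. HCl in MeOH/H2O at 40 °C hydrolyses the imidate and removes the acetal together, with no acid-sensitive chain present, to give 5-(benzyloxy)-4-hydroxy-6-methoxyisobenzofuran-1(3H)-one F7. Hydrogenolysis (H2, Pd/C, EtOAc) gives 4,5-dihydroxy-6-methoxyisobenzofuran-1(3H)-one F8. A Mitsunobu etherification with one equivalent of diol 3 should then alkylate the more acidic C5 hydroxyl, para to the lactone carbonyl, as is known for 3,4-dihydroxybenzoates. The fallback comes back to the route at the target 25.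

Further compounds
F1 | step 11 | 4-(benzyloxy)-2-formyl-5-methoxy-3-(methoxymethoxy)benzoic acid | COc1cc(C(=O)O)c(C=O)c(OCOC)c1OCc1ccccc1
F2 | step 11 | 5-(benzyloxy)-6-methoxy-4-(methoxymethoxy)isobenzofuran-1(3H)-one | COc1cc2c(c(OCOC)c1OCc1ccccc1)COC2=O
F3 | step 11 | 5-hydroxy-6-methoxy-4-(methoxymethoxy)isobenzofuran-1(3H)-one | COc1cc2c(c(OCOC)c1O)COC2=O
F4 | step 6 | 3-(benzyloxy)-4-methoxy-2-(methoxymethoxy)phenyl isopropylcarbamate | COCOc1c(OC(=O)NC(C)C)ccc(OC)c1OCc1ccccc1
F5 | step 6 | 3-(benzyloxy)-4-methoxy-2-(methoxymethoxy)-6-(trimethylsilyl)phenyl isopropylcarbamate | COCOc1c(OC(=O)NC(C)C)c([Si](C)(C)C)cc(OC)c1OCc1ccccc1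
F6 | step 13 | N-tert-butyl-5-(benzyloxy)-6-methoxy-4-(methoxymethoxy)isobenzofuran-1(3H)-imine | COc1cc2c(c(OCOC)c1OCc1ccccc1)COC2=NC(C)(C)C
F7 | step 13 | 5-(benzyloxy)-4-hydroxy-6-methoxyisobenzofuran-1(3H)-one | COc1cc2c(c(O)c1OCc1ccccc1)COC2=O
F8 | step 13 | 4,5-dihydroxy-6-methoxyisobenzofuran-1(3H)-one | COc1cc2c(c(O)c1O)COC2=O
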